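**Plan**
Retrosynthesis: the aryl ester C–O bond, the C6–CH3 bond and the C1–isopropyl bond are cut first. The C8–OH/C8a–H pair is traced back to a C8=C8a enone, and the hydroazulene is then cut at C3a–C8a and C7–C8 in one (5+2) disconnection.
Enabling feature: in seven-membered ring A the ketone carbon C5 lies between C4 (next to the quaternary, methyl-bearing fusion carbon C3a) and the C6–C7 ethano unit. C5 can therefore be the silyloxy carbon of a cyclopropane (C6, C7 its CH2 groups), C3a=C4 its vinyl group, C8a≡C8 an alkyne and C1–C3 of five-membered ring B the tether.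
Forward: pent-4-yn-1-ol is elaborated as an open chain (E-enoate, siloxyvinylcyclopropane, ynone). Rings B and A close together in the rhodium step, followed by oxygenation at C8, isopropyl addition and esterification at C1, and the ring A enone.
Stereochemistry: C3a from the chiral rhodium bisphosphine catalyst, C8 by epoxidation anti to the 3a-methyl, C8a by kinetic protonation of a samarium enolate (trans fusion), C1 by isopropyl addition anti to the 3a-methyl.

Key step: step 8

Remarks. Locants are those of azulene: C1 (ester, isopropyl), C2, C3, C3a (quaternary CH3), C4, C5 (C=O), C6 (CH3), C7, C8 (OH), C8a (H). TES = triethylsilyl, TBS = tert-butyldimethylsilyl, TMS = trimethylsilyl, DMP = Dess–Martin periodinane.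
Assumption: the sense of induction of the rhodium–BINAP catalyst on this substrate cannot be predicted with confidence. BINAP stands for whichever antipode delivers the (3aR) cycloadduct, to be settled by a first experiment.

Step 1
Reactants: 1 pent-4-yn-1-ol
Product: 2 triethyl(pent-4-yn-1-yloxy)silane
Conditions: TESCl, imidazole, CH2Cl2, 0 °C to rt
Reagents that add atoms: chlorotriethylsilane, CC[Si](Cl)(CC)CC
Why: Standard O-silylation of a primary alcohol gives an ether that tolerates the aluminium, magnesium and titanium reagents ahead and is later the only silyl group attacked by the Swern reagent.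

Step 2
Reactants: 2 triethyl(pent-4-yn-1-yloxy)silane
Product: 4 ethyl (2E)-3-methyl-6-(TESO)hex-2-enoate, via alkenyldimethylalane 3 (not isolated)
Conditions: Me3Al, Cp2ZrCl2 (cat.), CH2Cl2, 0 °C to rt; then ClCO2Et, 0 °C to rt
Reagents that add atoms: trimethylaluminium, C[Al](C)C; ethyl chloroformate, CCOC(=O)Cl
Why: Zirconium-catalysed Negishi carboalumination adds CH3 and Al syn across the terminal alkyne with methyl on the inner carbon, and acylation of the alkenylalane by the chloroformate with retention should give the E-trisubstituted enoate stereospecifically.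

Step 3
Reactants: 4 ethyl (2E)-3-methyl-6-(TESO)hex-2-enoate
Product: 5 1-[(1E)-2-methyl-5-(TESO)pent-1-en-1-yl]cyclopropan-1-ol
Conditions: EtMgBr (3 equiv, slow addition), Ti(OiPr)4 (0.3 equiv), THF, 0 °C to rt
Reagents that add atoms: ethylmagnesium bromide, CC[Mg]Br
Why: Kulinkovich cyclopropanation, in which the catalytically generated titanacyclopropane acts as a 1,2-dicarbanion on the ester carbonyl; β,β-disubstituted enoates are accepted substrates and the hindered double bond keeps its geometry.

Step 4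
Reactants: 5 1-[(1E)-2-methyl-5-(TESO)pent-1-en-1-yl]cyclopropan-1-ol
Product: 6 tert-butyldimethyl{1-[(1E)-2-methyl-5-(TESO)pent-1-en-1-yl]cyclopropoxy}silane
Conditions: TBSOTf, 2,6-lutidine, CH2Cl2, −78 °C
Reagents that add atoms: tert-butyldimethylsilyl trifluoromethanesulfonate, CC(C)(C)[Si](C)(C)OS(=O)(=O)C(F)(F)F
Why: Silyl triflate silylation of a tertiary cyclopropanol under lutidine buffering installs the robust silyloxy group of the five-carbon component without acid-induced ring expansion.

Step 5
Reactants: 6 tert-butyldimethyl{1-[(1E)-2-methyl-5-(TESO)pent-1-en-1-yl]cyclopropoxy}silane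
Product: 8 (4E)-5-[1-(TBSO)cyclopropyl]-4-methylpent-4-enal, via alkoxydimethylsulfonium chloride 7 (not isolated)
Conditions: (COCl)2, DMSO, CH2Cl2, −78 to −40 °C; then Et3N, −78 °C to rt
Reagents that add atoms: none
Why: Swern oxidation applied directly to a primary triethylsilyl ether: chlorodimethylsulfonium chloride exchanges the unhindered O–SiEt3 for O–SMe2+ while the tertiary TBS ether is too hindered to react, and triethylamine then releases the aldehyde without a separate acidic deprotection.

Step 6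
Reactants: 8 (4E)-5-[1-(TBSO)cyclopropyl]-4-methylpent-4-enal
Product: 9 (6E)-7-[1-(TBSO)cyclopropyl]-6-methylhept-6-en-1-yn-3-ol (racemic)
Conditions: HC≡CMgBr, THF, −78 to 0 °C
Reagents that add atoms: ethynylmagnesium bromide, C#C[Mg]Br
Why: Grignard 1,2-addition to an unhindered aldehyde; the carbinol configuration is irrelevant because the centre is oxidised in the next step.

Step 7
Reactants: 9 (6E)-7-[1-(TBSO)cyclopropyl]-6-methylhept-6-en-1-yn-3-ol
Product: 10 (6E)-7-[1-(TBSO)cyclopropyl]-6-methylhept-6-en-1-yn-3-one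
Conditions: DMP, NaHCO3, CH2Cl2, 0 °C to rt
Reagents that add atoms: none
Why: Dess–Martin oxidation of a secondary propargylic alcohol under buffered, non-acidic conditions should give the terminal ynone and spare the acid-sensitive siloxyvinylcyclopropane.

Step 8
Reactants: 10 (6E)-7-[1-(TBSO)cyclopropyl]-6-methylhept-6-en-1-yn-3-one
Product: 11 (3aR)-5-(TBSO)-3a-methyl-3,3a,6,7-tetrahydroazulen-1(2H)-one
Conditions: [Rh(BINAP)]SbF6 (10 mol %; ligand antipode chosen to deliver (3aR)-11), ClCH2CH2Cl (0.02 M), 40 °C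
Reagents that add atoms: none
Why: Cationic monovalent rhodium binds the ynone alkyne and the alkene of the siloxyvinylcyclopropane, oxidative cyclisation bonds the inner alkyne carbon to the methyl-bearing alkene carbon, the adjacent strained cyclopropane bond then shifts to rhodium to give an eight-membered alkyl–Rh–vinyl rhodacycle, and reductive elimination joins the terminal alkyne carbon to the former cyclopropane CH2 while the silyl enol ether double bond appears. The closest known reaction type is the rhodium-catalysed intramolecular vinylcyclopropane–alkyne (5+2) cycloaddition, which is established for 1-alkoxy- and 1-siloxy-vinylcyclopropanes, for electron-poor alkynes and with chiral bisphosphine ligands; a fully substituted alkene terminus lies at the edge of that scope. Ring B (five-membered) closes in the oxidative cyclisation as a tether-enforced C3a–C8a coupling, and ring A (seven-membered) closes by C(sp2)–C(sp3) reductive elimination (C7–C8) from the ring-expanded rhodacycle. The only new stereocentre, quaternary C3a, is set when the chiral Rh–BINAP fragment selects one enantioface of the trisubstituted alkene during oxidative cyclisation. The step needs regioselectivity, face selectivity and chemoselectivity over alkyne oligomerisation: the three-atom tether fixes which termini meet, the unsubstituted cyclopropane offers two equivalent bonds to cleave, the E geometry keeps the tether trans to the cyclopropane so the reactive s-cis conformer is reachable, and high dilution favours the intramolecular path.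

Step 9
Reactants: 11 (3aR)-5-(TBSO)-3a-methyl-3,3a,6,7-tetrahydroazulen-1(2H)-one
Product: 12 (3aR,8S,8aR)-5-(TBSO)-8,8a-epoxy-3a-methyl-2,3,3a,6,7,8-hexahydroazulen-1(8aH)-one (oxirane oxygen anti to the 3a-methyl)
Conditions: t-BuOOH (decane), DBU, CH2Cl2, 0 °C to rt
Reagents that add atoms: tert-butyl hydroperoxide, CC(C)(C)OO
Why: Nucleophilic Weitz–Scheffer-type epoxidation: the peroxide anion adds reversibly to C8 of the s-cis enone and the enolate closes on oxygen at C8a from the face opposite the neighbouring 3a-methyl, which sets C8, while the electron-rich silyl enol ether is inert to a nucleophilic oxidant.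

Step 10
Reactants: 12 (3aR,8S,8aR)-5-(TBSO)-8,8a-epoxy-3a-methyl-2,3,3a,6,7,8-hexahydroazulen-1(8aH)-one
Product: 13 (3aR,8S,8aS)-5-(TBSO)-8-hydroxy-3a-methyl-2,3,3a,6,7,8-hexahydroazulen-1(8aH)-one
Conditions: SmI2 (2.5 equiv), THF/MeOH, −90 °C
Reagents that add atoms: none
Why: Reductive opening of an α,β-epoxy ketone by SmI2: two single-electron transfers cleave the C8a–O bond to a samarium enolate while C8 keeps its configuration, and kinetic protonation by methanol from the face opposite the 3a-methyl (the face of the samarium-bound C8 alkoxide) should give the trans-fused β-hydroxy ketone.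

Step 11
Reactants: 13 (3aR,8S,8aS)-5-(TBSO)-8-hydroxy-3a-methyl-2,3,3a,6,7,8-hexahydroazulen-1(8aH)-one
Product: 14 (3aR,8S,8aS)-5,8-bis(TBSO)-3a-methyl-2,3,3a,6,7,8-hexahydroazulen-1(8aH)-one
Conditions: TBSOTf, 2,6-lutidine, CH2Cl2, −78 °C
Reagents that add atoms: tert-butyldimethylsilyl trifluoromethanesulfonate, CC(C)(C)[Si](C)(C)OS(=O)(=O)C(F)(F)F
Why: Low-temperature silyl triflate protection of an aldol-type secondary alcohol, which blocks retro-aldol cleavage and later O-acylation at C8 without enolising the epimerisable C8a centre.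

Step 12
Reactants: 14 (3aR,8S,8aS)-5,8-bis(TBSO)-3a-methyl-2,3,3a,6,7,8-hexahydroazulen-1(8aH)-one
Product: 15 (1R,3aR,8S,8aS)-5,8-bis(TBSO)-3a-methyl-1-(propan-2-yl)-1,2,3,3a,6,7,8,8a-octahydroazulen-1-ol
Conditions: i-PrMgCl, CeCl3 (anhydrous), THF, −78 to 0 °C
Reagents that add atoms: isopropylmagnesium chloride, CC(C)[Mg]Cl
Why: CeCl3-promoted Grignard 1,2-addition to a hindered, enolisable ketone, in which the cerium additive suppresses enolisation toward C8a and β-hydride reduction, and attack on C1 from the face opposite the axial 3a-methyl places the isopropyl trans and the new hydroxyl cis to that methyl.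

Step 13
Reactants: 16 4-hydroxybenzoic acid
Product: 17 tert-butyldimethylsilyl 4-(TBSO)benzoate
Conditions: TBSCl (2.2 equiv), imidazole, DMF, rt
Reagents that add atoms: tert-butylchlorodimethylsilane, CC(C)(C)[Si](C)(C)Cl
Why: Exhaustive silylation protects the phenol and turns the acid into a silyl ester that can be converted to the acid chloride under neutral conditions.

Step 14
Reactants: 17 tert-butyldimethylsilyl 4-(TBSO)benzoate
Product: 18 4-(TBSO)benzoyl chloride
Conditions: (COCl)2, DMF (cat.), CH2Cl2, 0 °C to rt; distillation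
Reagents that add atoms: oxalyl chloride, ClC(=O)C(=O)Cl
Why: Vilsmeier-type conversion of a silyl ester into the acid chloride with oxalyl chloride and catalytic DMF, which releases no HCl and so leaves the aryl silyl ether in place.

Step 15
Reactants: 15 (1R,3aR,8S,8aS)-5,8-bis(TBSO)-3a-methyl-1-(propan-2-yl)-1,2,3,3a,6,7,8,8a-octahydroazulen-1-ol; 18 4-(TBSO)benzoyl chloride
Product: 20 (1R,3aR,8S,8aS)-5,8-bis(TBSO)-3a-methyl-1-(propan-2-yl)-1,2,3,3a,6,7,8,8a-octahydroazulen-1-yl 4-(TBSO)benzoate, via lithium alkoxide 19 (not isolated)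
Conditions: n-BuLi, THF, −78 °C; then 18, −78 °C to rt
Reagents that add atoms: none
Why: O-acylation of a lithium tertiary alkoxide by an aroyl chloride, the standard route to hindered tertiary benzoates, carried out while every other oxygen is silylated and the ring A ketone is still masked as its silyl enol ether so that no enolisable carbonyl competes.

Step 16
Reactants: 20 (1R,3aR,8S,8aS)-5,8-bis(TBSO)-3a-methyl-1-(propan-2-yl)-1,2,3,3a,6,7,8,8a-octahydroazulen-1-yl 4-(TBSO)benzoate
Product: 21 (1R,3aR,8S,8aS)-8-(TBSO)-3a-methyl-5-oxo-1-(propan-2-yl)decahydroazulen-1-yl 4-(TBSO)benzoate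
Conditions: 1 M aq. HCl, THF, 0 °C
Reagents that add atoms: none
Why: Acid-catalysed hydrolysis of a silyl enol ether proceeds by C-protonation and is expected to be much faster than cleavage of the hindered secondary alkyl silyl ether or the acid-stable aryl silyl ether, so only the C5 ketone is unmasked.

Step 17
Reactants: 21 (1R,3aR,8S,8aS)-8-(TBSO)-3a-methyl-5-oxo-1-(propan-2-yl)decahydroazulen-1-yl 4-(TBSO)benzoate
Product: 23 (1R,3aR,8S,8aS)-8-(TBSO)-3a,6-dimethyl-5-oxo-1-(propan-2-yl)decahydroazulen-1-yl 4-(TBSO)benzoate (C6 epimers), via lithium enolate 22 (not isolated)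
Conditions: LDA (1.1 equiv), THF, −78 °C; then MeI, −78 to −30 °C
Reagents that add atoms: iodomethane, CI
Why: Kinetic enolate alkylation: lithium diisopropylamide should remove a C6 proton in preference to the neopentyl C4 protons beside quaternary C3a, the non-enolisable hindered ester is not attacked, and the C6 configuration is irrelevant because the centre becomes sp2 in the next step.

Step 18
Reactants: 23 (1R,3aR,8S,8aS)-8-(TBSO)-3a,6-dimethyl-5-oxo-1-(propan-2-yl)decahydroazulen-1-yl 4-(TBSO)benzoate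
Product: 25 (1R,3aR,8S,8aS)-8-(TBSO)-3a,6-dimethyl-5-oxo-1-(propan-2-yl)-1,2,3,3a,4,5,8,8a-octahydroazulen-1-yl 4-(TBSO)benzoate, via trimethylsilyl enol ether 24 (not isolated)
Conditions: TMSOTf, Et3N, CH2Cl2, 0 °C to rt; solvent exchange; then Pd(OAc)2 (1.1 equiv), MeCN, rt
Reagents that add atoms: none
Why: Saegusa–Ito oxidation: equilibrating silylation favours the more substituted C5=C6 enol ether, palladation at C6 is followed by β-hydride elimination into the ring toward C7 to give the conjugated endocyclic enone, and the C4 side cannot be dehydrogenated because C3a carries no hydrogen.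

Step 19
Reactants: 25 (1R,3aR,8S,8aS)-8-(TBSO)-3a,6-dimethyl-5-oxo-1-(propan-2-yl)-1,2,3,3a,4,5,8,8a-octahydroazulen-1-yl 4-(TBSO)benzoate
Product: 26 (1R,3aR,8S,8aS)-8-hydroxy-3a,6-dimethyl-5-oxo-1-(propan-2-yl)-1,2,3,3a,4,5,8,8a-octahydroazulen-1-yl 4-hydroxybenzoate
Conditions: HF·pyridine, pyridine, THF, 0 °C to rt
Reagents that add atoms: none
Why: Fluoride-mediated global desilylation under mildly acidic buffering removes the aryl and the secondary alkyl silyl groups without forming alkoxides, which could move the aroyl group from the tertiary to the C8 oxygen or isomerise the γ-hydroxy enone.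

**Compound list**
1 | pent-4-yn-1-ol | C#CCCCO | starting material
2 | triethyl(pent-4-yn-1-yloxy)silane | C#CCCCO[Si](CC)(CC)CC | intermediate
3 | dimethyl[(1E)-2-methyl-5-(TESO)pent-1-en-1-yl]alane | C[Al](C)/C=C(\C)CCCO[Si](CC)(CC)CC | intermediate
4 | ethyl (2E)-3-methyl-6-(TESO)hex-2-enoate | CCOC(=O)/C=C(\C)CCCO[Si](CC)(CC)CC | intermediate
5 | 1-[(1E)-2-methyl-5-(TESO)pent-1-en-1-yl]cyclopropan-1-ol | OC1(CC1)/C=C(\C)CCCO[Si](CC)(CC)CC | intermediate
6 | tert-butyldimethyl{1-[(1E)-2-methyl-5-(TESO)pent-1-en-1-yl]cyclopropoxy}silane | CC[Si](CC)(CC)OCCC/C(C)=C/C1(O[Si](C)(C)C(C)(C)C)CC1 | intermediate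
7 | {[(4E)-5-[1-(TBSO)cyclopropyl]-4-methylpent-4-en-1-yl]oxy}dimethylsulfonium chloride | C[S+](C)OCCC/C(C)=C/C1(O[Si](C)(C)C(C)(C)C)CC1.[Cl-] | intermediate
8 | (4E)-5-[1-(TBSO)cyclopropyl]-4-methylpent-4-enal | O=CCC/C(C)=C/C1(O[Si](C)(C)C(C)(C)C)CC1 | intermediate
9 | (6E)-7-[1-(TBSO)cyclopropyl]-6-methylhept-6-en-1-yn-3-ol (racemic) | C#CC(O)CC/C(C)=C/C1(O[Si](C)(C)C(C)(C)C)CC1 | intermediate
10 | (6E)-7-[1-(TBSO)cyclopropyl]-6-methylhept-6-en-1-yn-3-one | C#CC(=O)CC/C(C)=C/C1(O[Si](C)(C)C(C)(C)C)CC1 | intermediate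
11 | (3aR)-5-(TBSO)-3a-methyl-3,3a,6,7-tetrahydroazulen-1(2H)-one | C1CC=C2[C@](C)(CCC2=O)C=C1O[Si](C)(C)C(C)(C)C | intermediate
12 | (3aR,8S,8aR)-5-(TBSO)-8,8a-epoxy-3a-methyl-2,3,3a,6,7,8-hexahydroazulen-1(8aH)-one | C1C[C@@H]3O[C@]32[C@](C)(CCC2=O)C=C1O[Si](C)(C)C(C)(C)C | intermediate
13 | (3aR,8S,8aS)-5-(TBSO)-8-hydroxy-3a-methyl-2,3,3a,6,7,8-hexahydroazulen-1(8aH)-one | C1C[C@H](O)[C@@H]2[C@](C)(CCC2=O)C=C1O[Si](C)(C)C(C)(C)C | intermediate
14 | (3aR,8S,8aS)-5,8-bis(TBSO)-3a-methyl-2,3,3a,6,7,8-hexahydroazulen-1(8aH)-one | C1C[C@H](O[Si](C)(C)C(C)(C)C)[C@@H]2[C@](C)(CCC2=O)C=C1O[Si](C)(C)C(C)(C)C | intermediate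
15 | (1R,3aR,8S,8aS)-5,8-bis(TBSO)-3a-methyl-1-(propan-2-yl)-1,2,3,3a,6,7,8,8a-octahydroazulen-1-ol | C1C[C@H](O[Si](C)(C)C(C)(C)C)[C@@H]2[C@](C)(CC[C@@]2(O)C(C)C)C=C1O[Si](C)(C)C(C)(C)C | intermediate
16 | 4-hydroxybenzoic acid | OC(=O)c1ccc(O)cc1 | starting material
17 | tert-butyldimethylsilyl 4-(TBSO)benzoate | CC(C)(C)[Si](C)(C)OC(=O)c1ccc(O[Si](C)(C)C(C)(C)C)cc1 | intermediate
18 | 4-(TBSO)benzoyl chloride | ClC(=O)c1ccc(O[Si](C)(C)C(C)(C)C)cc1 | intermediate
19 | lithium alkoxide of 15 | C1C[C@H](O[Si](C)(C)C(C)(C)C)[C@@H]2[C@](C)(CC[C@@]2(O[Li])C(C)C)C=C1O[Si](C)(C)C(C)(C)C | intermediate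
20 | (1R,3aR,8S,8aS)-5,8-bis(TBSO)-3a-methyl-1-(propan-2-yl)-1,2,3,3a,6,7,8,8a-octahydroazulen-1-yl 4-(TBSO)benzoate | C1C[C@H](O[Si](C)(C)C(C)(C)C)[C@@H]2[C@](C)(CC[C@@]2(OC(=O)c3ccc(O[Si](C)(C)C(C)(C)C)cc3)C(C)C)C=C1O[Si](C)(C)C(C)(C)C | intermediate
21 | (1R,3aR,8S,8aS)-8-(TBSO)-3a-methyl-5-oxo-1-(propan-2-yl)decahydroazulen-1-yl 4-(TBSO)benzoate | C1C[C@H](O[Si](C)(C)C(C)(C)C)[C@@H]2[C@](C)(CC[C@@]2(OC(=O)c3ccc(O[Si](C)(C)C(C)(C)C)cc3)C(C)C)CC1=O | intermediate
22 | lithium C5=C6 enolate of 21 | [Li]OC1=CC[C@H](O[Si](C)(C)C(C)(C)C)[C@@H]2[C@](C)(CC[C@@]2(OC(=O)c3ccc(O[Si](C)(C)C(C)(C)C)cc3)C(C)C)C1 | intermediate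
23 | (1R,3aR,8S,8aS)-8-(TBSO)-3a,6-dimethyl-5-oxo-1-(propan-2-yl)decahydroazulen-1-yl 4-(TBSO)benzoate (C6 epimers) | CC1C[C@H](O[Si](C)(C)C(C)(C)C)[C@@H]2[C@](C)(CC[C@@]2(OC(=O)c3ccc(O[Si](C)(C)C(C)(C)C)cc3)C(C)C)CC1=O | intermediate
24 | (1R,3aR,8S,8aS)-8-(TBSO)-3a,6-dimethyl-1-(propan-2-yl)-5-(trimethylsilyloxy)-1,2,3,3a,4,7,8,8a-octahydroazulen-1-yl 4-(TBSO)benzoate | C[Si](C)(C)OC1=C(C)C[C@H](O[Si](C)(C)C(C)(C)C)[C@@H]2[C@](C)(CC[C@@]2(OC(=O)c3ccc(O[Si](C)(C)C(C)(C)C)cc3)C(C)C)C1 | intermediate
25 | (1R,3aR,8S,8aS)-8-(TBSO)-3a,6-dimethyl-5-oxo-1-(propan-2-yl)-1,2,3,3a,4,5,8,8a-octahydroazulen-1-yl 4-(TBSO)benzoate | CC1=C[C@H](O[Si](C)(C)C(C)(C)C)[C@@H]2[C@](C)(CC[C@@]2(OC(=O)c3ccc(O[Si](C)(C)C(C)(C)C)cc3)C(C)C)CC1=O | intermediate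
26 | (1R,3aR,8S,8aS)-8-hydroxy-3a,6-dimethyl-5-oxo-1-(propan-2-yl)-1,2,3,3a,4,5,8,8a-octahydroazulen-1-yl 4-hydroxybenzoate | CC1=C[C@H](O)[C@@H]2[C@](C)(CC[C@@]2(OC(=O)c2ccc(O)cc2)C(C)C)CC1=O | target

**Count**
Total steps: 19. Longest linear sequence: 17 (steps 1–12 and 15–19 from pent-4-yn-1-ol); steps 13–14 prepare the acid chloride.

**Steps most likely to fail**

Step 8. The oxidative cyclisation may be slow at the fully substituted alkene carbon, so that oligomerisation of the electron-poor terminal alkyne takes over, or the bisphosphine may discriminate the alkene faces poorly. The fallback moves stereocontrol from the catalyst to the substrate and lowers the oxidation level of the two-carbon partner. Setting out from 10, reduction with (S)-Alpine-Borane, a reagent established for terminal ynones, should give (3S,6E)-7-[1-(TBSO)cyclopropyl]-6-methylhept-6-en-1-yn-3-ol F1. This hydroxy enyne is cyclised with achiral [Rh(CO)2Cl]2 in 1,2-dichloroethane at 60 °C, the carbinol centre in the tether being expected to bias the alkene face, to give (1S,3aR)-5-(TBSO)-3a-methyl-1,2,3,3a,6,7-hexahydroazulen-1-ol F2. Hydroxyl cis to the 3a-methyl is assumed; the antipodal borane would be used if the opposite relative sense were found. Oxidation of the allylic alcohol with MnO2 erases the auxiliary centre and comes back to the route at 11.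

Step 15. Acylation of the congested lithium alkoxide may be too slow, leaving the aroyl chloride to be consumed by adventitious nucleophiles or the alkoxide to fragment on warming. The fallback makes the aryl–carbonyl bond instead of the oxygen–acyl bond, so the hindered oxygen meets only a small electrophile. Setting out from 15, deprotonation with n-BuLi and capture with 1,1'-carbonyldiimidazole should give (1R,3aR,8S,8aS)-5,8-bis(TBSO)-3a-methyl-1-(propan-2-yl)-1,2,3,3a,6,7,8,8a-octahydroazulen-1-yl 1H-imidazole-1-carboxylate F3. The aryl Grignard reagent [4-(TBSO)phenyl]magnesium bromide F4, made from (4-bromophenoxy)(tert-butyl)dimethylsilane and magnesium in THF, then adds to the imidazolide carbonyl at −78 to 0 °C with loss of imidazolide (ester synthesis from Grignard reagents and alkyl imidazole-1-carboxylates). The hindered tertiary ester resists a second addition, and the sequence comes back to the route at 20.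

Step 12. The ketone may enolise toward C8a, followed by β-elimination of the C8 silyloxy group, or the carbonyl may be reduced by β-hydride transfer from the isopropyl reagent. The fallback uses an sp2 nucleophile without β-hydrogens and adds the two hydrogens afterwards. Setting out from 14, isopropenylmagnesium bromide with CeCl3 in THF should give (1S,3aR,8S,8aS)-5,8-bis(TBSO)-3a-methyl-1-(prop-1-en-2-yl)-1,2,3,3a,6,7,8,8a-octahydroazulen-1-ol F5 by the same anti-to-methyl attack. Hydrogenation with H2 and RhCl(PPh3)3 in benzene/ethanol saturates only the unhindered 1,1-disubstituted alkene, the trisubstituted silyl enol ether beside the quaternary carbon being left alone, and comes back to the route at 15.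

**Further compounds**
F1 | step 8 | (3S,6E)-7-[1-(TBSO)cyclopropyl]-6-methylhept-6-en-1-yn-3-ol | C#C[C@@H](O)CC/C(C)=C/C1(O[Si](C)(C)C(C)(C)C)CC1
F2 | step 8 | (1S,3aR)-5-(TBSO)-3a-methyl-1,2,3,3a,6,7-hexahydroazulen-1-ol | C1CC=C2[C@](C)(CC[C@@H]2O)C=C1O[Si](C)(C)C(C)(C)C
F3 | step 15 | (1R,3aR,8S,8aS)-5,8-bis(TBSO)-3a-methyl-1-(propan-2-yl)-1,2,3,3a,6,7,8,8a-octahydroazulen-1-yl 1H-imidazole-1-carboxylate | C1C[C@H](O[Si](C)(C)C(C)(C)C)[C@@H]2[C@](C)(CC[C@@]2(OC(=O)n3ccnc3)C(C)C)C=C1O[Si](C)(C)C(C)(C)C
F4 | step 15 | [4-(TBSO)phenyl]magnesium bromide | CC(C)(C)[Si](C)(C)Oc1ccc([Mg]Br)cc1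
F5 | step 12 | (1S,3aR,8S,8aS)-5,8-bis(TBSO)-3a-methyl-1-(prop-1-en-2-yl)-1,2,3,3a,6,7,8,8a-octahydroazulen-1-ol | C1C[C@H](O[Si](C)(C)C(C)(C)C)[C@@H]2[C@](C)(CC[C@@]2(O)C(C)=C)C=C1O[Si](C)(C)C(C)(C)C
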